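**Retrosynthetic overview**

1. The formyl group of the target is traced back through the pyrrol-2-ylcarbinol to the ethyl ester, i.e. to ethyl 5-nonadecyl-1H-pyrrole-2-carboxylate.
2. The aromatic ring is traced back to a 3,4-bis(phenylsulfonyl)pyrrolidine-2-carboxylate, from which two benzenesulfinates are lost with base; no oxidant is needed.
3. The pyrrolidine (the only ring, formed once) is opened at C2–C3 and C4–C5 into a silver azomethine ylide of a glycinate aldimine and (E)-1,2-bis(phenylsulfonyl)ethylene as an acetylene equivalent.
4. The aldimine comes from icosanal (made from icosan-1-ol) and glycine ethyl ester hydrochloride.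
5. Feature carrying the strategy: the C5–N1–C2 arc of the pyrrole ring, with the nonadecyl chain on C5 and the formyl carbon on C2, is the icosanal/glycine ester imine; C3 and C4 carry only hydrogen and are a bare two-carbon unit.

Key step: step 3

Remark: the cycloadduct is expected as a racemic mixture of the two endo/exo diastereomers; one (2,5-cis, 3,4-trans) is drawn, and both converge on the same pyrrole in step 4, so they are not separated.

**Step 1**
Reactants: 1 icosan-1-ol
Product: 2 icosanal
Conditions: TEMPO (10 mol %), PhI(OAc)2 (1.1 equiv), CH2Cl2, rt
Reagents that add atoms: none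
Why: Oxoammonium (TEMPO) oxidation of a primary alcohol stops at the aldehyde when no water is present; the aldehyde is used promptly because long-chain aldehydes autoxidise and trimerise on storage.

**Step 2**
Reactants: 2 icosanal; 3 glycine ethyl ester hydrochloride
Product: 5 ethyl (E)-N-icosylideneglycinate, via glycine ethyl ester 4 (not isolated)
Conditions: Et3N (1.1 equiv), MgSO4, CH2Cl2, 0 °C to rt; filter, concentrate, use at once
Reagents that add atoms: none
Why: Imine condensation (Schiff base formation): Et3N frees amine 4, MgSO4 takes up the water, and the E-aldimine should form under non-acidic conditions; it is not chromatographed because enolisable N-alkylidene glycinates tautomerise and hydrolyse on silica.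

**Step 3**
Reactants: 5 ethyl (E)-N-icosylideneglycinate; 6 (E)-1,2-bis(phenylsulfonyl)ethylene
Product: 8 rac-ethyl (2S,3S,4S,5R)-5-nonadecyl-3,4-bis(phenylsulfonyl)pyrrolidine-2-carboxylate, via silver azomethine ylide 7 (not isolated)
Conditions: AgOAc (10 mol %, monovalent silver), Et3N (20 mol %), THF, 0 °C to rt, dark
Reagents that add atoms: none
Why: AgOAc binds the imine nitrogen and the ester carbonyl of 5, which acidifies the glycine CH2 enough for Et3N to give the chelated, W-shaped N-silver azomethine ylide 7; this 2-azaallyl anion adds across the doubly activated C=C of 6, either concertedly or by Michael addition followed by Mannich closure, and protonolysis of the N–Ag bond by Et3NH+ releases 8 and returns the catalyst. The closest known reaction type is the silver- or copper-catalysed 1,3-dipolar cycloaddition of glycinate aldimines with vinyl sulfones and 1,2-bis(sulfonyl)ethylenes. The pyrrolidine ring closes by an intermolecular [3+2] cycloaddition that forms C2–C3 and C4–C5 (in the stepwise limit the closing event is a 5-endo-trig Mannich attack of the α-sulfonyl carbanion on the silver-bound imine carbon). C2 and C5 should come out cis because the chelate fixes the W geometry of the dipole and the addition is suprafacial, C3 and C4 trans because the E geometry of 6 is carried over, and the endo or exo sense (which sulfonyl group sits cis to the ester) is left uncontrolled, the product being racemic. The selectivity that matters is chemoselectivity, since metalation and cycloaddition must outrun imine–enamine tautomerisation and self-condensation of the enolisable aldimine; the chelation-acidified α-proton (weak base, 0 °C), the freshly made imine and the high electrophilicity of 6 should secure it. Regiochemistry does not arise because 6 is symmetrical, and none of the four stereocentres survives step 4.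

**Step 4**
Reactants: 8 rac-ethyl (2S,3S,4S,5R)-5-nonadecyl-3,4-bis(phenylsulfonyl)pyrrolidine-2-carboxylate
Product: 10 ethyl 5-nonadecyl-1H-pyrrole-2-carboxylate, via monosulfonyl 2-pyrroline 9 (not isolated)
Conditions: DBU (3 equiv), THF, rt to 50 °C
Reagents that add atoms: none
Why: Two successive base-induced sulfinate eliminations (E1cB): DBU removes the C2–H (α to ester and nitrogen) and expels the C3 sulfonyl group to give enamino ester 9, which should lose the second sulfinate by a nitrogen-assisted 1,4-elimination and tautomerise to the 1H-pyrrole, driven by aromatisation and erasing all four stereocentres.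

**Step 5**
Reactants: 10 ethyl 5-nonadecyl-1H-pyrrole-2-carboxylate
Product: 11 (5-nonadecyl-1H-pyrrol-2-yl)methanol
Conditions: i-Bu2AlH (3.5 equiv), THF/toluene, −40 to 0 °C; aq. potassium sodium tartrate; crude used at once
Reagents that add atoms: none
Why: Aluminium hydride reduction of an ester: the first equivalent deprotonates N–H and further hydride takes the ester through the aldehyde to the aluminium alkoxide, while low temperature and a neutral tartrate work-up should keep the acid-sensitive pyrrol-2-ylcarbinol from ionising.

**Step 6**
Reactants: 11 (5-nonadecyl-1H-pyrrol-2-yl)methanol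
Product: 12 5-nonadecyl-1H-pyrrole-2-carbaldehyde
Conditions: activated MnO2 (15 equiv), CH2Cl2, rt
Reagents that add atoms: none
Why: MnO2 oxidation of an activated (heterobenzylic) alcohol: the pyrrol-2-ylcarbinol should be oxidised under neutral heterogeneous conditions to the 2-formylpyrrole, a vinylogous formamide that resists over-oxidation.

**Compound list**

1 | icosan-1-ol | CCCCCCCCCCCCCCCCCCCCO | starting material
2 | icosanal | CCCCCCCCCCCCCCCCCCCC=O | intermediate
3 | glycine ethyl ester hydrochloride | CCOC(=O)CN.Cl | starting material
4 | glycine ethyl ester (free base) | CCOC(=O)CN | intermediate (not isolated)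
5 | ethyl (E)-N-icosylideneglycinate | CCCCCCCCCCCCCCCCCCC/C=N/CC(=O)OCC | intermediate
6 | (E)-1,2-bis(phenylsulfonyl)ethylene | O=S(=O)(/C=C/S(=O)(=O)c1ccccc1)c1ccccc1 | starting material
7 | N,O-chelated silver azomethine ylide of 5 (W-shaped, written as the silver enolate) | CCCCCCCCCCCCCCCCCCC/C=N/C=C(/OCC)O[Ag] | intermediate (not isolated)
8 | rac-ethyl (2S,3S,4S,5R)-5-nonadecyl-3,4-bis(phenylsulfonyl)pyrrolidine-2-carboxylate (2,5-cis, 3,4-trans; one enantiomer drawn) | CCOC(=O)[C@@H]1N[C@H](CCCCCCCCCCCCCCCCCCC)[C@H](S(=O)(=O)c2ccccc2)[C@H]1S(=O)(=O)c3ccccc3 | intermediate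
9 | ethyl 5-nonadecyl-4-(phenylsulfonyl)-4,5-dihydro-1H-pyrrole-2-carboxylate (racemic, diastereomer mixture) | CCOC(=O)C1=CC(S(=O)(=O)c2ccccc2)C(CCCCCCCCCCCCCCCCCCC)N1 | intermediate (not isolated)
10 | ethyl 5-nonadecyl-1H-pyrrole-2-carboxylate | CCCCCCCCCCCCCCCCCCCc1ccc(C(=O)OCC)[nH]1 | intermediate
11 | (5-nonadecyl-1H-pyrrol-2-yl)methanol | CCCCCCCCCCCCCCCCCCCc1ccc(CO)[nH]1 | intermediate
12 | 5-nonadecyl-1H-pyrrole-2-carbaldehyde | CCCCCCCCCCCCCCCCCCCc1ccc(C=O)[nH]1 | target

**Step count**

Total steps: 6. Longest linear sequence: 6 (from icosan-1-ol 1).

**Steps most likely to fail, with fallbacks**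

Step 3 (cycloaddition). The linear aldimine 5 may tautomerise to its enamine and self-condense, or hydrolyse, faster than it is metalated. The alkyl-substituted ylide is also less stabilised than aryl ones, so conjugate addition of amines to 6 may compete. The fallback builds the ring by a Paal–Knorr synthesis that involves no imine ylide, and it sets out from icosanal 2. Addition of the Grignard reagent made from 2-(2-bromoethyl)-1,3-dioxolane and Mg turnings (THF, below 30 °C) should give racemic 1-(1,3-dioxolan-2-yl)docosan-3-ol F1. Dess–Martin oxidation (NaHCO3, CH2Cl2) should give 1-(1,3-dioxolan-2-yl)docosan-3-one F2. Heating F2 with NH4OAc in aqueous AcOH unmasks the γ-keto aldehyde and should close it by Paal–Knorr condensation to 2-nonadecyl-1H-pyrrole F3. Vilsmeier–Haack formylation (POCl3, DMF, 0 °C to rt, then aq. NaOAc) at the free α-position then rejoins the route at the target 12.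

Step 5 (reduction). The electron-rich pyrrol-2-ylcarbinol, or its aluminium alkoxide, may ionise to an azafulvenium ion. That would lead to over-reduction to the 2-methylpyrrole or to oligomerisation during work-up and concentration. The fallback reaches the aldehyde oxidation level without a free carbinol, and it sets out from ester 10. Saponification (NaOH, EtOH/H2O, 70 °C; acidification to pH 4 at 0 °C) should give 5-nonadecyl-1H-pyrrole-2-carboxylic acid F4. Amide coupling with MeNH(OMe)·HCl (EDC·HCl, HOBt, i-Pr2NEt, CH2Cl2) should give N-methoxy-N-methyl-5-nonadecyl-1H-pyrrole-2-carboxamide F5. Weinreb amide reduction with LiAlH4 (THF, 0 °C) proceeds through a chelated tetrahedral intermediate that releases the aldehyde only on aqueous work-up, and rejoins the route at 12.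

Step 4 (aromatisation). The sequence may stall after loss of the first sulfinate. Carbanion chemistry may also divert it, by retro-Mannich ring opening or by air oxidation of a vinyl sulfone intermediate to a 3-sulfonylpyrrole. The fallback removes the sulfonyl groups reductively and then dehydrogenates, and it sets out from cycloadduct 8. Na(Hg) (sodium amalgam) with Na2HPO4 in MeOH/THF at −20 °C should effect a Julia-type reductive 1,2-elimination of the vicinal bis-sulfone to give rac-ethyl cis-5-nonadecyl-2,5-dihydro-1H-pyrrole-2-carboxylate F6. Dehydrogenation of this 3-pyrroline with DDQ (toluene, rt) rejoins the route at pyrrole ester 10.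

**Further compounds**

F1 | step 3 | 1-(1,3-dioxolan-2-yl)docosan-3-ol (racemic) | CCCCCCCCCCCCCCCCCCCC(O)CCC1OCCO1
F2 | step 3 | 1-(1,3-dioxolan-2-yl)docosan-3-one | CCCCCCCCCCCCCCCCCCCC(=O)CCC1OCCO1
F3 | step 3 | 2-nonadecyl-1H-pyrrole | CCCCCCCCCCCCCCCCCCCc1ccc[nH]1
F4 | step 5 | 5-nonadecyl-1H-pyrrole-2-carboxylic acid | CCCCCCCCCCCCCCCCCCCc1ccc(C(=O)O)[nH]1
F5 | step 5 | N-methoxy-N-methyl-5-nonadecyl-1H-pyrrole-2-carboxamide | CCCCCCCCCCCCCCCCCCCc1ccc(C(=O)N(C)OC)[nH]1
F6 | step 4 | rac-ethyl cis-5-nonadecyl-2,5-dihydro-1H-pyrrole-2-carboxylate (one enantiomer drawn) | CCOC(=O)[C@@H]1N[C@H](CCCCCCCCCCCCCCCCCCC)C=C1
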